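## Retrosynthetic overview

- No ring is formed: the benzene ring and all seven carbons are bought as 4-methylcatechol.
- Target ⇒ a 2-hydroxy-p-quinone methide plus hydrogen disulfate. The benzylic C–O(sulfate) bond and the aryl O–SO3 bond are made together by 1,6-addition; the quinone methide's single carbonyl oxygen (para to CH2) is what distinguishes the two catechol oxygens.
- Quinone methide ⇒ its tautomer, 3,4,6-tribromo-5-methyl-o-benzoquinone ⇒ tribromo-4-methylcatechol (two-electron oxidation).
- Tribromo-4-methylcatechol ⇒ 4-methylcatechol + 3 Br2.

Assumption: the target has no stereocentre (it is achiral), so no enantiomer has to be chosen; it is written as the free bis(hydrogen sulfate) and is isolated via its disodium salt.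

## Route

Step 1
Reactants: 1 4-methylbenzene-1,2-diol (4-methylcatechol)
Product: 2 3,4,6-tribromo-5-methylbenzene-1,2-diol
Conditions: Br2 (3.05 equiv), AcOH, 10 → 25 °C; aq. NaHSO3 quench
Reagents that add atoms: bromine, BrBr
Why: Electrophilic aromatic bromination: each of the three free ring positions is ortho or para to an OH, the ring is then full so substitution stops at the tribromide, and the acidic medium (AcOH/HBr) disfavours oxidation of the catechol to the quinone; no stereocentre is involved.

Step 2
Reactants: 2 3,4,6-tribromo-5-methylbenzene-1,2-diol
Product: 3 3,4,6-tribromo-5-methylcyclohexa-3,5-diene-1,2-dione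
Conditions: Ag2O (2.0 equiv), Na2SO4, Et2O, 0 °C, dark, 20 min; filter (Celite), concentrate at 0 °C, crystallise (Et2O–pentane, −20 °C)
Reagents that add atoms: none
Why: Willstätter oxidation of a catechol to the o-benzoquinone with silver(I) oxide: a neutral, anhydrous two-electron oxidation in which the drying agent takes up the water formed, the fully substituted ring offers no position for conjugate addition, and the short contact time in the cold keeps the quinone from tautomerising; no stereocentre is involved.

Step 3
Reactants: 3 3,4,6-tribromo-5-methylcyclohexa-3,5-diene-1,2-dione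
Product: 5 [2,3,6-tribromo-5-hydroxy-4-(sulfooxy)phenyl]methyl hydrogen sulfate, via quinone methide 4 (not isolated)
Conditions: premixed SO3·DMF/Bu4NHSO4 (1.2 equiv each), 2,6-di-tert-butyl-4-methylpyridine (0.2 equiv), CH2Cl2–MeCN, −40 → 0 °C, dark; sodium 2-ethylhexanoate (2.2 equiv, disodium salt); Dowex 50 (H+), 0 °C
Reagents that add atoms: tetrabutylammonium hydrogen sulfate, CCCC[N+](CCCC)(CCCC)CCCC.OS(=O)(=O)[O-]; sulfur trioxide–N,N-dimethylformamide complex, CN(C)C=O.O=S(=O)=O
Why: Proposed new method: tautomerisation-triggered 1,6-sulfato-sulfation of an o-quinone — the acidic hydrogen disulfate (formed from SO3·DMF and Bu4NHSO4) and the hindered pyridine/pyridinium pair catalyse vinylogous enolisation of the one carbonyl that is conjugated with the methyl-bearing carbon, which turns 3 into quinone methide 4 with its only remaining carbonyl oxygen para to the exocyclic CH2 and the other oxygen already an OH; that carbonyl oxygen attacks sulfur of hydrogen disulfate while the expelled hydrogen sulfate collapses on the exocyclic carbon within the ion pair, so the benzylic C–O bond and the aryl O–SO3 bond form in one rearomatising event; premature 1,6-addition of hydrogen sulfate gives a para-hydroxybenzyl sulfate that re-ionises to 4 and is only a reservoir, whereas the para-O-sulfonated product cannot re-ionise, and the meta OH stays free because no phenoxide or dienolate is made in quantity (the base is weak, hindered and substoichiometric) and the anionic reagent does not sulfonate a neutral, hindered, hydrogen-bonded phenol; the closest known reaction types are the tautomerisation of 4-alkyl-o-quinones to 2-hydroxy-p-quinone methides with capture of a nucleophile at the benzylic carbon, the 1,6-additions of HX, acyl halides and anhydrides across Zincke-type quinone methides, and phenol sulfation by pyrosulfate or SO3 complexes.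

## Compound list

1 | 4-methylbenzene-1,2-diol (4-methylcatechol) | Cc1ccc(O)c(O)c1 | starting material
2 | 3,4,6-tribromo-5-methylbenzene-1,2-diol | Cc1c(Br)c(O)c(O)c(Br)c1Br | intermediate
3 | 3,4,6-tribromo-5-methylcyclohexa-3,5-diene-1,2-dione | CC1=C(Br)C(=O)C(=O)C(Br)=C1Br | intermediate
4 | 2,3,5-tribromo-6-hydroxy-4-methylidenecyclohexa-2,5-dien-1-one | C=C1C(Br)=C(O)C(=O)C(Br)=C1Br | intermediate
5 | [2,3,6-tribromo-5-hydroxy-4-(sulfooxy)phenyl]methyl hydrogen sulfate | O=S(=O)(O)OCc1c(Br)c(O)c(OS(=O)(=O)O)c(Br)c1Br | target

## Step count and risks

Total steps: 3. Longest linear sequence: 3 steps (1 → 2 → 3 → 5).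

**Most likely to fail, first: step 3 (the proposed new step).** The regiochemical argument is a mechanistic hypothesis and is the main uncertainty.
- The tautomerisation of 3 to 4 may be slow under the buffered acid, or its equilibrium may lie on the quinone side, so that everything depends on the trapping.
- If the reservoir catechol benzylic sulfate is O-sulfonated before it re-ionises, the two oxygens are no longer distinguished and the regioisomer or a bis-aryl sulfate results. A stronger or more abundant base would do the same through O-sulfonation of the dienolate.
- 4 may oligomerise, and DMF or MeCN may capture the benzylic carbon.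
- Diagnostic: the wrong isomer keeps a free para-OH, so its benzylic sulfate is solvolysed in MeOH through the quinone methide, whereas 5 is inert. This also allows its removal by anion exchange.

The fallback uses known chemistry only. It sets out from 2 and comes back at 5. Zincke–Auwers side-chain bromination (Br2 1.1 equiv, ClCH2CH2Cl, 60 °C, sealed, dark) gives 3,4,6-tribromo-5-(bromomethyl)benzene-1,2-diol F1. Kornblum oxidation (DMSO, NaHCO3, 60 °C) gives 2,3,6-tribromo-4,5-dihydroxybenzaldehyde F2. Its monoanion (NaHCO3 1.0 equiv, DMF) is the phenoxide para to the formyl group, as in the selective 4-O-alkylation of protocatechualdehyde. O-Sulfation with SO3·NMe3 (1.1 equiv) gives 2,3,6-tribromo-5-hydroxy-4-(sulfooxy)benzaldehyde F3. NaBH4 (MeOH/H2O, 0 °C) reduces this to [2,3,6-tribromo-5-hydroxy-4-(sulfooxy)phenyl]methanol F4. SO3·pyridine (1.1 equiv, DMF, 0 °C) then sulfates the primary alcohol in preference to the hindered, hydrogen-bonded phenol and gives 5.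

**Second: step 2.** The quinone may tautomerise on the basic oxide surface or on concentration to 4, which then adds the water formed or oligomerises; the oxidation may also stay incomplete. The fallback gives up 3 as an isolated compound and replaces the two-flask sequence by a one-flask oxidation–sulfato-sulfation in which the quinone is only a transient. It sets out from 2 and comes back at 5. Compound 2 is oxidised with Ag2O over 3 Å MS in CH2Cl2 at −20 °C in the dark, and the cold suspension is filtered under argon straight into the precooled hydrogen disulfate/hindered pyridine solution of step 3, so that 3 is consumed as it arrives and is never concentrated. New compounds on its way: none F0.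

**Third: step 1.** The catechol may be oxidised to quinone and tar, or mixtures of bromination levels may form. The fallback masks the catechol. It sets out from 1 and comes back at 2. Methylation (Me2SO4, K2CO3, acetone) gives 1,2-dimethoxy-4-methylbenzene F5. Exhaustive bromination (Br2 3.3 equiv, Fe cat., CHCl3, reflux) gives 1,2,4-tribromo-5,6-dimethoxy-3-methylbenzene F6. BBr3 (CH2Cl2, −78 → 25 °C) then demethylates to 2.

Further compounds
F1 | step 3 | 3,4,6-tribromo-5-(bromomethyl)benzene-1,2-diol | BrCc1c(Br)c(O)c(O)c(Br)c1Br
F2 | step 3 | 2,3,6-tribromo-4,5-dihydroxybenzaldehyde | O=Cc1c(Br)c(O)c(O)c(Br)c1Br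
F3 | step 3 | 2,3,6-tribromo-5-hydroxy-4-(sulfooxy)benzaldehyde | O=Cc1c(Br)c(O)c(OS(=O)(=O)O)c(Br)c1Br
F4 | step 3 | [2,3,6-tribromo-5-hydroxy-4-(sulfooxy)phenyl]methanol | OCc1c(Br)c(O)c(OS(=O)(=O)O)c(Br)c1Br
F0 | step 2 | none | none
F5 | step 1 | 1,2-dimethoxy-4-methylbenzene | COc1ccc(C)cc1OC
F6 | step 1 | 1,2,4-tribromo-5,6-dimethoxy-3-methylbenzene | COc1c(OC)c(Br)c(C)c(Br)c1Br
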